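(The readings were generated by integration with made-up constants; noise was put on by code.)

The west run levels at 75.2% of its substrate, more than the 49.9% of the north-east run, though both were charged the same partner.

| setting | west | north-east | noon | spring | midnight | dawn | summer |
|---|---|---|---|---|---|---|---|
| substrate | 1 M | 1.5 M | 1.5 M | 1.5 M | 1.5 M | 1.5 M | 1.5 M |
| partner | 0.75 M | 0.75 M | 1.20 M | 0.250 M | 0.400 M | 0.500 M | 0.750 M |
| free catalyst | 150 mM | 75 mM | 150 mM | 150 mM | 150 mM | 150 mM | 150 mM |
| remark | run made earlier | run made earlier |  |  |  |  |  |
| time |  |  | 5.0 h | 5.0 h | 5.0 h | 5.0 h | 5.0 h |

| run | time / h | target / % | substrate / % |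
|---|---|---|---|
| west | 0.417 | 28.5 | 69.7 |
| west | 1.00 | 53.2 | 43.6 |
| west | 2.00 | 73.4 | 21.1 |
| west | 3.00 | 75.2 | 13.9 |
| north-east | 0.833 | 27.9 | 72.6 |
| north-east | 1.50 | 40.6 | 57.2 |
| north-east | 2.50 | 49.9 | 46.5 |
| north-east | 3.00 | 49.0 | 44.8 |

(readings scatter by 0.5 percentage points)

* the flasks put in order of amount of target, in percent of the substrate charged, best first, at 5.0 h (noon / spring / midnight / dawn / summer)
* the amount of target, in percent of the substrate charged of the flask you put first, at 5.0 h
* the amount of target, in percent of the substrate charged of the flask you put last, at 5.0 h

I reckon with two extreme flasks. In the first, the catalyst is infinitely quick, so each partner gives one target and partner is the limiting reagent. The yield is then the partner ceiling, c(partner)/c(substrate) 16.7%, printed here for spring. The same ratio gives 75.0% for west and 50.0% for north-east, close to where those runs level.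

In the second, partner is endless and the catalyst takes up substrate at a steady first-order pace. The first west reading gives a first-order constant of 0.866 /h, and the asked flasks carry the same 150 mM of catalyst. This clock flask has used 98.7% of its substrate by 5.0 h.

I expect the real flask at or under the lower of the two. Noon has the highest ceiling, 80.0%, and that is still less than the clock, so I expect the ceilings to hold.

Now I put that answer back. At the last west reading, 10.9% of the substrate is neither target nor substrate. I place it on catalyst intermediate A, the resting state once partner thins, which in the west run can hold 15.0% of the substrate charged. Noon, with the most partner, therefore needs by my reckoning 90.0% of its substrate, less than its charge. On the clock this takes 2.66 h. The clock slows as catalyst parks, but 5.0 h is about twice that. So I commit to the order of partner charges, with noon at 80.0% and spring at 16.7%.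

The forecast gave noon > summer > dawn > midnight > spring, with 79.5% and 16.6%, holding that “target is capped by partner, one target per partner”.

The flasks give noon > summer > dawn > midnight > spring, with 80.0% for noon and 16.7% for spring.

    catalyst intermediate C → free catalyst + target (k = 85.2 /min)
    substrate → decomposition product (k = 2.53 × 10⁻⁵ /min)
    partner + catalyst intermediate A → catalyst intermediate B (k = 1.24 /M/min)
    substrate + free catalyst → catalyst intermediate A (k = 0.105 /M/min)
    catalyst intermediate B → catalyst intermediate C (k = 21.8 /min)

Spring's ceiling of 16.7% can be carried to a neighbour of spring charged with 0.60 M of substrate, partner and catalyst held. I reckon that the ceiling rises to 41.7%, that catalyst intermediate A takes 25.0%, and that 33.3% of the substrate stays. That flask holds 41.7% target, 24.9% catalyst intermediate A and 33.1% substrate.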